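## Retrosynthetic overview

1. Enabling feature (cyclohepta[b]furan numbering): the lactone oxygen on C8a and the ring ketone C5 are 1,4-related across the seven-membered ring (C8a–C3a–C4–C5). C8a–O plus C5=O is therefore the open form of an 8-oxabicyclo[3.2.1]octane bridged ketal, and this oxygen can first serve as the oxygen of a carbonyl ylide (a 3-oxidopyrylium) spanning C8a and C5.
2. Key disconnection: C8a–C3a and C4–C5 together, by (5+2) cycloaddition of the 6-methoxy-3-oxidopyrylium 11 (its five carbons become C8a, C8, C7, C6, C5; generated from the acyclic (Z)-diazoketone ester 8 on a chiral dirhodium catalyst) with two carbons of the allenic diester 10 (C3a, C4).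
3. Everything else enters on the oxygen-bridge (exo) face of the bicycle: CH3 at C6 (cuprate), OH at C7 (Rubottom), H at C8 (directed hydride), H at C3a (hydrogenation); the 2-methylbutanoate, a CH2NMe2 handle for the methylidene and the crotonoyl chain are attached on the bicycle.
4. One acid treatment opens the ketal to the C5 ketone and the C8a hydroxyl, removes the extra carboxyl on C4 and closes the lactone; a Hofmann-type elimination then releases the methylidene.
5. Ring order: pyrylium ring (temporary) → seven-membered carbocycle as the oxabicycle (both in step 6) → γ-lactone (step 17).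

Key step: step 6

Remark: bicyclic intermediates are numbered as 8-oxabicyclo[3.2.1]octanes (C1, C2, C3, C4, C5, C6, C7, O8 become C8a, C8, C7, C6, C5, C4, C3a, O1 of the target); TBDPS = tert-butyldiphenylsilyl; Rh2(S-TCPTTL)4 = dirhodium tetrakis[N-tetrachlorophthaloyl-(S)-tert-leucinate].
Assumption: Rh2(S-TCPTTL)4 is taken to give the (1R,5R) adduct; if its sense of induction is the opposite one, the enantiomeric catalyst Rh2(R-TCPTTL)4 is used instead.
Assumption: 1, 9 and 17 are purchased.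
Remark: 12–18 are carried as mixtures at C6 and at the ethylidene double bond (and may contain the C6=C7 tautomer), and 19–28 as two epimers at the carbon bearing CH2NMe2; these elements are written without descriptor and are all erased by steps 11, 12, 17 and 18.

## Route

Step 1
Reactants: 1 tert-butyldiphenyl(prop-2-yn-1-yloxy)silane
Product: 3 methyl 4-(TBDPS-oxy)but-2-ynoate, via lithium acetylide 2 (not isolated)
Conditions: n-BuLi, THF, −78 °C; then ClCO2Me, −78 → 0 °C
Reagents that add atoms: methyl chloroformate COC(=O)Cl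
Why: C-acylation of a lithium acetylide with a chloroformate is a standard route to 2-ynoates, and the bulky silyl ether is chosen because, unlike a benzyl ether, it should not form an oxonium ylide with the later carbenoid.

Step 2
Reactants: 3 methyl 4-(TBDPS-oxy)but-2-ynoate
Product: 4 methyl (2Z)-3-iodo-4-(TBDPS-oxy)but-2-enoate
Conditions: NaI, AcOH, 70 °C
Reagents that add atoms: sodium iodide [Na+].[I-]
Why: Hydroiodination of a 2-ynoate (conjugate addition of iodide, then anti protonation) should give the (Z)-3-iodoenoate, which fixes the cis relation of the ester and the future acyl group that the key step needs.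

Step 3
Reactants: 4 methyl (2Z)-3-iodo-4-(TBDPS-oxy)but-2-enoate
Product: 6 methyl (2Z)-4-oxo-3-(TBDPS-oxymethyl)pent-2-enoate, via ethoxydiene 5 (not isolated)
Conditions: tributyl(1-ethoxyvinyl)stannane, Pd(PPh3)4 (5 mol %), CuI (10 mol %), DMF, 50 °C; then 1 M HCl, THF, 0 °C
Reagents that add atoms: tributyl(1-ethoxyvinyl)stannane CCCC[Sn](CCCC)(CCCC)C(=C)OCC; water O
Why: Stille coupling proceeds with retention of the alkene geometry, and brief acid hydrolysis of the enol ether unmasks the acetyl group without touching the silyl ether.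

Step 4
Reactants: 6 methyl (2Z)-4-oxo-3-(TBDPS-oxymethyl)pent-2-enoate
Product: 8 methyl (2Z)-5-diazo-4-oxo-3-(TBDPS-oxymethyl)pent-2-enoate, via trifluoroacetyl diketone 7 (not isolated)
Conditions: LiN(SiMe3)2, THF, −78 °C, then CF3CO2CH2CF3; crude 7, MsN3, Et3N, H2O, MeCN, 23 °C
Reagents that add atoms: methanesulfonyl azide CS(=O)(=O)N=[N+]=[N-]
Why: Detrifluoroacetylative Regitz diazo transfer (kinetic methyl-ketone enolate, trifluoroacetylation, diazo transfer with loss of the activating group) is the standard way to α'-diazo enones and avoids diazomethane, which would add to the electron-poor alkene.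

Step 5
Reactants: 9 di-tert-butyl 3-oxopentanedioate
Product: 10 di-tert-butyl penta-2,3-dienedioate
Conditions: 2-chloro-1,3-dimethylimidazolinium chloride, Et3N, CH2Cl2, 0 → 23 °C
Reagents that add atoms: none
Why: Dehydration of a 3-oxoglutarate through its O-imidazolinium enol ether and 1,2-elimination is the established preparation of allene-1,3-dicarboxylates.

Step 6
Reactants: 8 methyl (2Z)-5-diazo-4-oxo-3-(TBDPS-oxymethyl)pent-2-enoate; 10 di-tert-butyl penta-2,3-dienedioate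
Product: 12 tert-butyl (1R,5R)-7-(2-tert-butoxy-2-oxoethylidene)-5-methoxy-2-oxo-3-(TBDPS-oxymethyl)-8-oxabicyclo[3.2.1]oct-3-ene-6-carboxylate, via oxidopyrylium ylide 11 (not isolated)
Conditions: Rh2(S-TCPTTL)4 (1 mol %), 10 (3 equiv), PhCF3, 23 °C, slow addition of 8
Reagents that add atoms: none
Why: The dirhodium carbenoid formed from 8 with loss of N2 is attacked by the carbonyl oxygen of the cis-disposed methyl ester to give the aromatic carbonyl ylide 11, whose C2 (α to the olate, later C8a) and C6 (the methoxy-bearing, oxocarbenium-like carbon, later C5) add suprafacially across one C=C of 10. The closest known reaction type is the tandem carbonyl ylide formation–1,3-dipolar cycloaddition of 2-(alkoxycarbonyl)phenyl diazomethyl ketones (1-alkoxy-2-benzopyrylium-4-olates) with electron-poor π-bonds under dirhodium tetracarboxylate catalysis, including its enantioselective form with chiral dirhodium carboxylates; here a (Z)-alkene takes the place of the benzo ring. Two rings close: the pyrylium ring by six-membered O–C bond formation at the carbenoid carbon, and the oxygen-bridged seven-membered carbocycle by a (5+2) cycloaddition of the five pyrylium carbons with two allene carbons. The two new stereocentres C1 and C5 form together, and their absolute sense is decided by which face of the planar, rhodium-associated ylide the chiral carboxylate ligands leave open. The regioselectivity the step needs is secured by polarity (the nucleophilic C2 bonds to the electrophilic central allene carbon, C6 to the ester-bearing terminus), and the symmetry-equivalent ends of 10 remove any choice between its two double bonds. The Z geometry fixed in step 2 lets the ester oxygen reach the carbenoid, and the configuration at C6 and the geometry of the new exocyclic alkene do not matter because steps 11 and 12 erase them.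

Step 7
Reactants: 12 tert-butyl (1R,5R)-7-(2-tert-butoxy-2-oxoethylidene)-5-methoxy-2-oxo-3-(TBDPS-oxymethyl)-8-oxabicyclo[3.2.1]oct-3-ene-6-carboxylate
Product: 13 tert-butyl (1R,4R,5R)-7-(2-tert-butoxy-2-oxoethylidene)-5-methoxy-4-methyl-3-(TBDPS-oxymethyl)-2-(trimethylsilyloxy)-8-oxabicyclo[3.2.1]oct-2-ene-6-carboxylate
Conditions: MeLi, CuI (Me2CuLi, 3 equiv), Me3SiCl, THF, −78 °C; Et3N, pH 7 buffer
Reagents that add atoms: methyllithium [Li]C; chlorotrimethylsilane C[Si](C)(C)Cl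
Why: Conjugate addition of the Gilman cuprate to the enone at C4 from the oxygen-bridge (exo) face, the lower face being covered by the C6–C7 bridge, sets the C4 methyl stereocentre and Me3SiCl traps the enolate; the first equivalent of cuprate only deprotonates the acidic C6–H, which returns on work-up.

Step 8
Reactants: 13 tert-butyl (1R,4R,5R)-7-(2-tert-butoxy-2-oxoethylidene)-5-methoxy-4-methyl-3-(TBDPS-oxymethyl)-2-(trimethylsilyloxy)-8-oxabicyclo[3.2.1]oct-2-ene-6-carboxylate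
Product: 15 tert-butyl (1R,3R,4R,5R)-7-(2-tert-butoxy-2-oxoethylidene)-3-hydroxy-5-methoxy-4-methyl-2-oxo-3-(TBDPS-oxymethyl)-8-oxabicyclo[3.2.1]octane-6-carboxylate, via silyloxy ketone 14 (not isolated)
Conditions: dimethyldioxirane, acetone/CH2Cl2, −78 → 0 °C; then citric acid, MeOH, 0 °C
Reagents that add atoms: dimethyldioxirane CC1(C)OO1
Why: Rubottom oxidation: the dioxirane should epoxidize only the electron-rich silyl enol ether, from the exo face as electrophiles do on enol derivatives of 8-oxabicyclo[3.2.1]octanones, so the C3 hydroxyl ends cis to the bridge and to the C4 methyl; silyl migration and mild acid then give the α-hydroxy ketone.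

Step 9
Reactants: 15 tert-butyl (1R,3R,4R,5R)-7-(2-tert-butoxy-2-oxoethylidene)-3-hydroxy-5-methoxy-4-methyl-2-oxo-3-(TBDPS-oxymethyl)-8-oxabicyclo[3.2.1]octane-6-carboxylate
Product: 16 tert-butyl (1R,2S,3R,4R,5R)-7-(2-tert-butoxy-2-oxoethylidene)-2,3-dihydroxy-5-methoxy-4-methyl-3-(TBDPS-oxymethyl)-8-oxabicyclo[3.2.1]octane-6-carboxylate
Conditions: Me4NBH(OAc)3, MeCN/AcOH (1:1), −30 → 0 °C
Reagents that add atoms: none
Why: Evans–Saksena hydroxyl-directed reduction: the C3 hydroxyl binds the triacetoxyborohydride and hands the hydride to the neighbouring C2 carbonyl on its own (exo) face, which should give the trans-2,3-diol with the C2 hydroxyl anti to the bridge while esters, ketal and enoate stay untouched.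

Step 10
Reactants: 16 tert-butyl (1R,2S,3R,4R,5R)-7-(2-tert-butoxy-2-oxoethylidene)-2,3-dihydroxy-5-methoxy-4-methyl-3-(TBDPS-oxymethyl)-8-oxabicyclo[3.2.1]octane-6-carboxylate; 17 (2R)-2-methylbutanoic acid
Product: 18 tert-butyl (1R,2S,3R,4R,5R)-7-(2-tert-butoxy-2-oxoethylidene)-3-hydroxy-5-methoxy-4-methyl-2-[(2R)-2-methylbutanoyloxy]-3-(TBDPS-oxymethyl)-8-oxabicyclo[3.2.1]octane-6-carboxylate
Conditions: DCC, DMAP (0.2 equiv), CH2Cl2, 0 → 23 °C
Reagents that add atoms: none
Why: Steglich esterification acylates the secondary C2 hydroxyl while the tertiary C3 hydroxyl stays free, and carbodiimide activation should not epimerize the α-branched acid.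

Step 11
Reactants: 18 tert-butyl (1R,2S,3R,4R,5R)-7-(2-tert-butoxy-2-oxoethylidene)-3-hydroxy-5-methoxy-4-methyl-2-[(2R)-2-methylbutanoyloxy]-3-(TBDPS-oxymethyl)-8-oxabicyclo[3.2.1]octane-6-carboxylate
Product: 19 tert-butyl (1R,2S,3R,4R,5R)-7-[1-tert-butoxy-3-(dimethylamino)-1-oxopropan-2-yl]-3-hydroxy-5-methoxy-4-methyl-2-[(2R)-2-methylbutanoyloxy]-3-(TBDPS-oxymethyl)-8-oxabicyclo[3.2.1]oct-6-ene-6-carboxylate
Conditions: CH2=NMe2 I (Eschenmoser's salt, 1.05 equiv), Et3N, CH2Cl2, −20 → 0 °C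
Reagents that add atoms: N,N-dimethylmethyleneiminium iodide C=[N+](C)C.[I-]
Why: Mannich reaction: the doubly activated C6–H (α to one ester, vinylogous to the other) is enolized by the amine base and the delocalized carbanion attacks the iminium ion at its unhindered exocyclic end, which brings in the future methylidene carbon and moves the double bond to C6=C7 whatever the starting isomer.

Step 12
Reactants: 19 tert-butyl (1R,2S,3R,4R,5R)-7-[1-tert-butoxy-3-(dimethylamino)-1-oxopropan-2-yl]-3-hydroxy-5-methoxy-4-methyl-2-[(2R)-2-methylbutanoyloxy]-3-(TBDPS-oxymethyl)-8-oxabicyclo[3.2.1]oct-6-ene-6-carboxylate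
Product: 20 tert-butyl (1R,2S,3R,4R,5R,6R,7S)-7-[1-tert-butoxy-3-(dimethylamino)-1-oxopropan-2-yl]-3-hydroxy-5-methoxy-4-methyl-2-[(2R)-2-methylbutanoyloxy]-3-(TBDPS-oxymethyl)-8-oxabicyclo[3.2.1]octane-6-carboxylate
Conditions: H2 (5 bar), Pd(OH)2/C, EtOAc/AcOH (20:1), 23 °C
Reagents that add atoms: none
Why: Heterogeneous catalytic hydrogenation adds both hydrogens syn from the exo face, the only face not covered by the three-carbon bridge, which sets C7–H (later C3a–H) cis to the oxygen bridge and puts both carbon substituents endo.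

Step 13
Reactants: 20 tert-butyl (1R,2S,3R,4R,5R,6R,7S)-7-[1-tert-butoxy-3-(dimethylamino)-1-oxopropan-2-yl]-3-hydroxy-5-methoxy-4-methyl-2-[(2R)-2-methylbutanoyloxy]-3-(TBDPS-oxymethyl)-8-oxabicyclo[3.2.1]octane-6-carboxylate
Product: 21 tert-butyl (1R,2S,3R,4R,5R,6R,7S)-7-[1-tert-butoxy-3-(dimethylamino)-1-oxopropan-2-yl]-3-hydroxy-3-(hydroxymethyl)-5-methoxy-4-methyl-2-[(2R)-2-methylbutanoyloxy]-8-oxabicyclo[3.2.1]octane-6-carboxylate
Conditions: HF·pyridine, pyridine/THF, 0 → 23 °C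
Reagents that add atoms: none
Why: Fluoride-driven desilylation under buffered, non-basic conditions frees the primary alcohol without acyl migration and leaves the tert-butyl esters and the bridged ketal intact.

Step 14
Reactants: 21 tert-butyl (1R,2S,3R,4R,5R,6R,7S)-7-[1-tert-butoxy-3-(dimethylamino)-1-oxopropan-2-yl]-3-hydroxy-3-(hydroxymethyl)-5-methoxy-4-methyl-2-[(2R)-2-methylbutanoyloxy]-8-oxabicyclo[3.2.1]octane-6-carboxylate
Product: 22 tert-butyl (1R,2S,3S,4R,5R,6R,7S)-7-[1-tert-butoxy-3-(dimethylamino)-1-oxopropan-2-yl]-3-formyl-3-hydroxy-5-methoxy-4-methyl-2-[(2R)-2-methylbutanoyloxy]-8-oxabicyclo[3.2.1]octane-6-carboxylate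
Conditions: SO3·pyridine, DMSO, i-Pr2NEt, CH2Cl2, 0 °C
Reagents that add atoms: none
Why: Parikh–Doering oxidation converts the only primary alcohol into the aldehyde, tolerates the tertiary amine and cannot oxidize the tertiary alcohol.

Step 15
Reactants: 22 tert-butyl (1R,2S,3S,4R,5R,6R,7S)-7-[1-tert-butoxy-3-(dimethylamino)-1-oxopropan-2-yl]-3-formyl-3-hydroxy-5-methoxy-4-methyl-2-[(2R)-2-methylbutanoyloxy]-8-oxabicyclo[3.2.1]octane-6-carboxylate
Product: 23 tert-butyl (1R,2S,3R,4R,5R,6R,7S)-7-[1-tert-butoxy-3-(dimethylamino)-1-oxopropan-2-yl]-3-hydroxy-3-[(2E)-1-hydroxybut-2-en-1-yl]-5-methoxy-4-methyl-2-[(2R)-2-methylbutanoyloxy]-8-oxabicyclo[3.2.1]octane-6-carboxylate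
Conditions: (E)-1-bromoprop-1-ene, t-BuLi, Et2O, −78 °C; CeCl3, THF, −78 °C; then 22; aq. NH4Cl
Reagents that add atoms: (E)-1-bromoprop-1-ene C/C=C/Br
Why: 1,2-Addition of an alkenylcerium reagent: bromine–lithium exchange keeps the E geometry and the weakly basic organocerium adds to the aldehyde only, leaving the three esters alone; the new carbinol centre is left uncontrolled because step 16 oxidizes it.

Step 16
Reactants: 23 tert-butyl (1R,2S,3R,4R,5R,6R,7S)-7-[1-tert-butoxy-3-(dimethylamino)-1-oxopropan-2-yl]-3-hydroxy-3-[(2E)-1-hydroxybut-2-en-1-yl]-5-methoxy-4-methyl-2-[(2R)-2-methylbutanoyloxy]-8-oxabicyclo[3.2.1]octane-6-carboxylate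
Product: 24 tert-butyl (1R,2S,3S,4R,5R,6R,7S)-3-[(2E)-but-2-enoyl]-7-[1-tert-butoxy-3-(dimethylamino)-1-oxopropan-2-yl]-3-hydroxy-5-methoxy-4-methyl-2-[(2R)-2-methylbutanoyloxy]-8-oxabicyclo[3.2.1]octane-6-carboxylate
Conditions: MnO2, CH2Cl2, 23 °C
Reagents that add atoms: none
Why: MnO2 oxidizes only the allylic secondary alcohol to the (E)-enone; the tertiary alcohol cannot react.

Step 17
Reactants: 24 tert-butyl (1R,2S,3S,4R,5R,6R,7S)-3-[(2E)-but-2-enoyl]-7-[1-tert-butoxy-3-(dimethylamino)-1-oxopropan-2-yl]-3-hydroxy-5-methoxy-4-methyl-2-[(2R)-2-methylbutanoyloxy]-8-oxabicyclo[3.2.1]octane-6-carboxylate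
Product: 27 (3aR,6R,7S,8S,8aR)-7-[(2E)-but-2-enoyl]-3-[(dimethylamino)methyl]-7-hydroxy-6-methyl-2,5-dioxooctahydro-2H-cyclohepta[b]furan-8-yl (2R)-2-methylbutanoate, via hydroxy keto diacid 25 (not isolated), via hydroxy keto acid 26 (not isolated)
Conditions: CF3CO2H/CH2Cl2/H2O (10:10:1), 0 → 30 °C; then aq. NaHCO3 to pH 8
Reagents that add atoms: water O
Why: Acid cascade of known events: protonation of the bridging oxygen opens the ketal to a methoxycarbenium ion that water turns into the C5 ketone and the C8a hydroxyl, both tert-butyl esters lose isobutene, the β-keto acid at C4 decarboxylates and the γ-hydroxy acid lactonizes to the trans-fused lactone; no stereocentre is touched and the protonated amine is inert.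

Step 18
Reactants: 27 (3aR,6R,7S,8S,8aR)-7-[(2E)-but-2-enoyl]-3-[(dimethylamino)methyl]-7-hydroxy-6-methyl-2,5-dioxooctahydro-2H-cyclohepta[b]furan-8-yl (2R)-2-methylbutanoate
Product: 29 (3aR,6R,7S,8S,8aR)-7-[(2E)-but-2-enoyl]-7-hydroxy-6-methyl-3-methylidene-2,5-dioxooctahydro-2H-cyclohepta[b]furan-8-yl (2R)-2-methylbutanoate, via methiodide 28 (not isolated)
Conditions: MeI, CH2Cl2, 23 °C; then aq. NaHCO3, EtOAc, 23 °C
Reagents that add atoms: none
Why: Hofmann-type elimination: quaternization makes the amine a leaving group and bicarbonate removes the acidic lactone α-proton (E1cB) to unveil the α-methylidene lactone under conditions too mild to epimerize C6 or to trigger retro-aldol cleavage at C7.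

## Compound list

1 | tert-butyldiphenyl(prop-2-yn-1-yloxy)silane | C#CCO[Si](c1ccccc1)(c1ccccc1)C(C)(C)C | starting material
2 | [3-(TBDPS-oxy)prop-1-yn-1-yl]lithium | [Li]C#CCO[Si](c1ccccc1)(c1ccccc1)C(C)(C)C | intermediate (not isolated)
3 | methyl 4-(TBDPS-oxy)but-2-ynoate | COC(=O)C#CCO[Si](c1ccccc1)(c1ccccc1)C(C)(C)C | intermediate
4 | methyl (2Z)-3-iodo-4-(TBDPS-oxy)but-2-enoate | COC(=O)/C=C(\I)CO[Si](c1ccccc1)(c1ccccc1)C(C)(C)C | intermediate
5 | methyl (2Z)-4-ethoxy-3-(TBDPS-oxymethyl)penta-2,4-dienoate | COC(=O)/C=C(\C(=C)OCC)CO[Si](c1ccccc1)(c1ccccc1)C(C)(C)C | intermediate (not isolated)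
6 | methyl (2Z)-4-oxo-3-(TBDPS-oxymethyl)pent-2-enoate | COC(=O)/C=C(\C(C)=O)CO[Si](c1ccccc1)(c1ccccc1)C(C)(C)C | intermediate
7 | methyl (2Z)-7,7,7-trifluoro-4,6-dioxo-3-(TBDPS-oxymethyl)hept-2-enoate | COC(=O)/C=C(\C(=O)CC(=O)C(F)(F)F)CO[Si](c1ccccc1)(c1ccccc1)C(C)(C)C | intermediate (not isolated)
8 | methyl (2Z)-5-diazo-4-oxo-3-(TBDPS-oxymethyl)pent-2-enoate | COC(=O)/C=C(\C(=O)C=[N+]=[N-])CO[Si](c1ccccc1)(c1ccccc1)C(C)(C)C | intermediate
9 | di-tert-butyl 3-oxopentanedioate | CC(C)(C)OC(=O)CC(=O)CC(=O)OC(C)(C)C | starting material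
10 | di-tert-butyl penta-2,3-dienedioate (racemic allene) | CC(C)(C)OC(=O)C=C=CC(=O)OC(C)(C)C | intermediate
11 | 6-methoxy-4-(TBDPS-oxymethyl)pyrylium-3-olate | [O-]c1c[o+]c(OC)cc1CO[Si](c2ccccc2)(c2ccccc2)C(C)(C)C | intermediate (not isolated)
12 | tert-butyl (1R,5R)-7-(2-tert-butoxy-2-oxoethylidene)-5-methoxy-2-oxo-3-(TBDPS-oxymethyl)-8-oxabicyclo[3.2.1]oct-3-ene-6-carboxylate (C6 and alkene geometry undefined) | O1[C@@H]2C(=CC(=O)OC(C)(C)C)C(C(=O)OC(C)(C)C)[C@@]1(OC)C=C(CO[Si](c1ccccc1)(c1ccccc1)C(C)(C)C)C2=O | intermediate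
13 | tert-butyl (1R,4R,5R)-7-(2-tert-butoxy-2-oxoethylidene)-5-methoxy-4-methyl-3-(TBDPS-oxymethyl)-2-(trimethylsilyloxy)-8-oxabicyclo[3.2.1]oct-2-ene-6-carboxylate (methyl syn to the oxygen bridge) | O1[C@@H]2C(=CC(=O)OC(C)(C)C)C(C(=O)OC(C)(C)C)[C@@]1(OC)[C@H](C)C(CO[Si](c1ccccc1)(c1ccccc1)C(C)(C)C)=C2O[Si](C)(C)C | intermediate
14 | 3-O-trimethylsilyl ether of 15 | O1[C@@H]2C(=CC(=O)OC(C)(C)C)C(C(=O)OC(C)(C)C)[C@@]1(OC)[C@H](C)[C@@](O[Si](C)(C)C)(CO[Si](c1ccccc1)(c1ccccc1)C(C)(C)C)C2=O | intermediate (not isolated)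
15 | tert-butyl (1R,3R,4R,5R)-7-(2-tert-butoxy-2-oxoethylidene)-3-hydroxy-5-methoxy-4-methyl-2-oxo-3-(TBDPS-oxymethyl)-8-oxabicyclo[3.2.1]octane-6-carboxylate (OH and CH3 syn to the bridge) | O1[C@@H]2C(=CC(=O)OC(C)(C)C)C(C(=O)OC(C)(C)C)[C@@]1(OC)[C@H](C)[C@@](O)(CO[Si](c1ccccc1)(c1ccccc1)C(C)(C)C)C2=O | intermediate
16 | tert-butyl (1R,2S,3R,4R,5R)-7-(2-tert-butoxy-2-oxoethylidene)-2,3-dihydroxy-5-methoxy-4-methyl-3-(TBDPS-oxymethyl)-8-oxabicyclo[3.2.1]octane-6-carboxylate (2-OH anti to the bridge) | O1[C@@H]2C(=CC(=O)OC(C)(C)C)C(C(=O)OC(C)(C)C)[C@@]1(OC)[C@H](C)[C@@](O)(CO[Si](c1ccccc1)(c1ccccc1)C(C)(C)C)[C@H]2O | intermediate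
17 | (2R)-2-methylbutanoic acid | CC[C@@H](C)C(=O)O | starting material
18 | tert-butyl (1R,2S,3R,4R,5R)-7-(2-tert-butoxy-2-oxoethylidene)-3-hydroxy-5-methoxy-4-methyl-2-[(2R)-2-methylbutanoyloxy]-3-(TBDPS-oxymethyl)-8-oxabicyclo[3.2.1]octane-6-carboxylate | O1[C@@H]2C(=CC(=O)OC(C)(C)C)C(C(=O)OC(C)(C)C)[C@@]1(OC)[C@H](C)[C@@](O)(CO[Si](c1ccccc1)(c1ccccc1)C(C)(C)C)[C@H]2OC(=O)[C@H](C)CC | intermediate
19 | tert-butyl (1R,2S,3R,4R,5R)-7-[1-tert-butoxy-3-(dimethylamino)-1-oxopropan-2-yl]-3-hydroxy-5-methoxy-4-methyl-2-[(2R)-2-methylbutanoyloxy]-3-(TBDPS-oxymethyl)-8-oxabicyclo[3.2.1]oct-6-ene-6-carboxylate | O1[C@@H]2C(C(CN(C)C)C(=O)OC(C)(C)C)=C(C(=O)OC(C)(C)C)[C@@]1(OC)[C@H](C)[C@@](O)(CO[Si](c1ccccc1)(c1ccccc1)C(C)(C)C)[C@H]2OC(=O)[C@H](C)CC | intermediate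
20 | tert-butyl (1R,2S,3R,4R,5R,6R,7S)-7-[1-tert-butoxy-3-(dimethylamino)-1-oxopropan-2-yl]-3-hydroxy-5-methoxy-4-methyl-2-[(2R)-2-methylbutanoyloxy]-3-(TBDPS-oxymethyl)-8-oxabicyclo[3.2.1]octane-6-carboxylate (both C6 and C7 substituents endo) | O1[C@@H]2[C@@H](C(CN(C)C)C(=O)OC(C)(C)C)[C@@H](C(=O)OC(C)(C)C)[C@@]1(OC)[C@H](C)[C@@](O)(CO[Si](c1ccccc1)(c1ccccc1)C(C)(C)C)[C@H]2OC(=O)[C@H](C)CC | intermediate
21 | 3-(hydroxymethyl) analogue of 20 (1R,2S,3R,4R,5R,6R,7S) | O1[C@@H]2[C@@H](C(CN(C)C)C(=O)OC(C)(C)C)[C@@H](C(=O)OC(C)(C)C)[C@@]1(OC)[C@H](C)[C@@](O)(CO)[C@H]2OC(=O)[C@H](C)CC | intermediate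
22 | 3-formyl analogue (1R,2S,3S,4R,5R,6R,7S) | O1[C@@H]2[C@@H](C(CN(C)C)C(=O)OC(C)(C)C)[C@@H](C(=O)OC(C)(C)C)[C@@]1(OC)[C@H](C)[C@@](O)(C=O)[C@H]2OC(=O)[C@H](C)CC | intermediate
23 | 3-[(2E)-1-hydroxybut-2-en-1-yl] analogue (carbinol epimers) | O1[C@@H]2[C@@H](C(CN(C)C)C(=O)OC(C)(C)C)[C@@H](C(=O)OC(C)(C)C)[C@@]1(OC)[C@H](C)[C@@](O)(C(O)/C=C/C)[C@H]2OC(=O)[C@H](C)CC | intermediate
24 | 3-[(2E)-but-2-enoyl] analogue (1R,2S,3S,4R,5R,6R,7S) | O1[C@@H]2[C@@H](C(CN(C)C)C(=O)OC(C)(C)C)[C@@H](C(=O)OC(C)(C)C)[C@@]1(OC)[C@H](C)[C@@](O)(C(=O)/C=C/C)[C@H]2OC(=O)[C@H](C)CC | intermediate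
25 | ring-opened hydroxy keto diacid (cycloheptanone with C8a–OH, C4–CO2H and the aminomethyl acetic acid side chain on C3a) | O[C@@H]1[C@@H](C(CN(C)C)C(=O)O)[C@@H](C(=O)O)C(=O)[C@H](C)[C@@](O)(C(=O)/C=C/C)[C@H]1OC(=O)[C@H](C)CC | intermediate (not isolated)
26 | decarboxylated hydroxy keto acid | O[C@@H]1[C@@H](C(CN(C)C)C(=O)O)CC(=O)[C@H](C)[C@@](O)(C(=O)/C=C/C)[C@H]1OC(=O)[C@H](C)CC | intermediate (not isolated)
27 | (3aR,6R,7S,8S,8aR)-7-[(2E)-but-2-enoyl]-3-[(dimethylamino)methyl]-7-hydroxy-6-methyl-2,5-dioxooctahydro-2H-cyclohepta[b]furan-8-yl (2R)-2-methylbutanoate | CN(C)CC1C(=O)O[C@@H]2[C@@H]1CC(=O)[C@H](C)[C@@](O)(C(=O)/C=C/C)[C@H]2OC(=O)[C@H](C)CC | intermediate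
28 | N-methyl quaternary ammonium iodide of 27 | C[N+](C)(C)CC1C(=O)O[C@@H]2[C@@H]1CC(=O)[C@H](C)[C@@](O)(C(=O)/C=C/C)[C@H]2OC(=O)[C@H](C)CC.[I-] | intermediate (not isolated)
29 | (3aR,6R,7S,8S,8aR)-7-[(2E)-but-2-enoyl]-7-hydroxy-6-methyl-3-methylidene-2,5-dioxooctahydro-2H-cyclohepta[b]furan-8-yl (2R)-2-methylbutanoate | C=C1C(=O)O[C@@H]2[C@@H]1CC(=O)[C@H](C)[C@@](O)(C(=O)/C=C/C)[C@H]2OC(=O)[C@H](C)CC | target

## Step count and risks

Total steps: 18. Longest linear sequence: 17 (steps 1–4 and 6–18; step 5 prepares the second component).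

Steps most likely to fail:

1. Step 6. The aromatic ylide may leave the chiral rhodium centre before it is trapped, so that the two faces are no longer told apart and the adduct forms with poor enantiofacial selectivity. Fallback, setting out from 8 and 10 and returning at 18: the cycloaddition is run with achiral Rh2(OAc)4 to give the racemate, that is 12 together with its enantiomer F1. Steps 7–9 on the racemate give, beside 13–16, the enantiomeric silyl enol ether F2, the enantiomeric silyloxy ketone F3 (not isolated), the enantiomeric hydroxy ketone F4 and the enantiomeric diol F5. Esterification of the racemic diol with enantiopure 17 as in step 10 gives 18 and the diastereomeric ester F6, which are separated by chromatography or crystallization; the route continues from 18.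

2. Step 12. The fully substituted C6=C7 double bond, flanked by two bridgeheads and facing the axial silyloxymethyl group of the quaternary C3, may take up hydrogen too slowly, so that saturation stays incomplete or the allylic C–O bridge is hydrogenolysed first. Fallback, setting out from 12 and returning at 20: the double bond is saturated before C3 becomes quaternary, and the hydroxyl is introduced afterwards by enolate oxidation. Me2CuLi followed by NH4Cl (no silyl trapping) gives the ketone F7; the Mannich reaction of step 11 gives the amino enoate F8; hydrogenation as in step 12 gives the saturated ketone F9. KN(SiMe3)2 and 2-(phenylsulfonyl)-3-phenyloxaziridine (Davis oxidation, exo face) give the hydroxy ketone F10, Me4NBH(OAc)3 gives the diol F11, and esterification with 17 (DCC, DMAP) gives 20.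

3. Step 4. Under the strong amide base the electron-poor (Z)-alkene may undergo conjugate addition or γ-deprotonation, which would scramble the Z geometry or lead to oligomers. Fallback, setting out from 4 and returning at 8: the Stille coupling is worked up without acid so that the ethoxydiene 5 is isolated; NBS in wet THF converts it into the bromomethyl ketone F12, and N,N'-ditosylhydrazine with DBU (alkylation, then double loss of sulfinate) turns this into 8 without a ketone enolate.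

## Further compounds

F1 | step 6 | enantiomer of 12 (1S,5S) | O1[C@H]2C(=CC(=O)OC(C)(C)C)C(C(=O)OC(C)(C)C)[C@]1(OC)C=C(CO[Si](c1ccccc1)(c1ccccc1)C(C)(C)C)C2=O
F2 | step 6 | enantiomer of 13 (1S,4S,5S) | O1[C@H]2C(=CC(=O)OC(C)(C)C)C(C(=O)OC(C)(C)C)[C@]1(OC)[C@@H](C)C(CO[Si](c1ccccc1)(c1ccccc1)C(C)(C)C)=C2O[Si](C)(C)C
F3 | step 6 | enantiomer of 14 | O1[C@H]2C(=CC(=O)OC(C)(C)C)C(C(=O)OC(C)(C)C)[C@]1(OC)[C@@H](C)[C@](O[Si](C)(C)C)(CO[Si](c1ccccc1)(c1ccccc1)C(C)(C)C)C2=O
F4 | step 6 | enantiomer of 15 (1S,3S,4S,5S) | O1[C@H]2C(=CC(=O)OC(C)(C)C)C(C(=O)OC(C)(C)C)[C@]1(OC)[C@@H](C)[C@](O)(CO[Si](c1ccccc1)(c1ccccc1)C(C)(C)C)C2=O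
F5 | step 6 | enantiomer of 16 (1S,2R,3S,4S,5S) | O1[C@H]2C(=CC(=O)OC(C)(C)C)C(C(=O)OC(C)(C)C)[C@]1(OC)[C@@H](C)[C@](O)(CO[Si](c1ccccc1)(c1ccccc1)C(C)(C)C)[C@@H]2O
F6 | step 6 | (2R)-2-methylbutanoate of F5, diastereomer of 18 | O1[C@H]2C(=CC(=O)OC(C)(C)C)C(C(=O)OC(C)(C)C)[C@]1(OC)[C@@H](C)[C@](O)(CO[Si](c1ccccc1)(c1ccccc1)C(C)(C)C)[C@@H]2OC(=O)[C@H](C)CC
F7 | step 12 | tert-butyl (1R,4R,5R)-7-(2-tert-butoxy-2-oxoethylidene)-5-methoxy-4-methyl-2-oxo-3-(TBDPS-oxymethyl)-8-oxabicyclo[3.2.1]octane-6-carboxylate (C3 epimers) | O1[C@@H]2C(=CC(=O)OC(C)(C)C)C(C(=O)OC(C)(C)C)[C@@]1(OC)[C@H](C)C(CO[Si](c1ccccc1)(c1ccccc1)C(C)(C)C)C2=O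
F8 | step 12 | tert-butyl (1R,4R,5R)-7-[1-tert-butoxy-3-(dimethylamino)-1-oxopropan-2-yl]-5-methoxy-4-methyl-2-oxo-3-(TBDPS-oxymethyl)-8-oxabicyclo[3.2.1]oct-6-ene-6-carboxylate | O1[C@@H]2C(C(CN(C)C)C(=O)OC(C)(C)C)=C(C(=O)OC(C)(C)C)[C@@]1(OC)[C@H](C)C(CO[Si](c1ccccc1)(c1ccccc1)C(C)(C)C)C2=O
F9 | step 12 | tert-butyl (1R,4R,5R,6R,7S)-7-[1-tert-butoxy-3-(dimethylamino)-1-oxopropan-2-yl]-5-methoxy-4-methyl-2-oxo-3-(TBDPS-oxymethyl)-8-oxabicyclo[3.2.1]octane-6-carboxylate | O1[C@@H]2[C@@H](C(CN(C)C)C(=O)OC(C)(C)C)[C@@H](C(=O)OC(C)(C)C)[C@@]1(OC)[C@H](C)C(CO[Si](c1ccccc1)(c1ccccc1)C(C)(C)C)C2=O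
F10 | step 12 | (1R,3R,4R,5R,6R,7S)-3-hydroxy derivative of F9 | O1[C@@H]2[C@@H](C(CN(C)C)C(=O)OC(C)(C)C)[C@@H](C(=O)OC(C)(C)C)[C@@]1(OC)[C@H](C)[C@@](O)(CO[Si](c1ccccc1)(c1ccccc1)C(C)(C)C)C2=O
F11 | step 12 | (1R,2S,3R,4R,5R,6R,7S)-2,3-diol from F10 | O1[C@@H]2[C@@H](C(CN(C)C)C(=O)OC(C)(C)C)[C@@H](C(=O)OC(C)(C)C)[C@@]1(OC)[C@H](C)[C@@](O)(CO[Si](c1ccccc1)(c1ccccc1)C(C)(C)C)[C@H]2O
F12 | step 4 | methyl (2Z)-5-bromo-4-oxo-3-(TBDPS-oxymethyl)pent-2-enoate | COC(=O)/C=C(\C(=O)CBr)CO[Si](c1ccccc1)(c1ccccc1)C(C)(C)C
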